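The route rests on cutting two bonds of the left-hand butenolide region at once: the C8–O bond of the α,β-unsaturated 12,8-lactone and the C13–C13′ bond that alone joins the two elemanolide halves (elemane numbering, right half primed). In the key step a C13′ radical from the right-hand lactone adds to C13 of a 2-(cyclohexenyl)acrylic acid, and the C11–C7–C8 allyl radical so formed is closed at C8 by the C12 carboxylate; the step exploits that C8 is the γ-carbon of the butenolide ring, allylic to C7=C11. Both precursors, a dienoic acid and a redox-active ester, derive from the two enantiomers of verbenone.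

Key step: step 14

Remark: both enantiomers of verbenone are taken to be commercial; as drawn, the two six-membered rings have opposite configurations at C5 and C10, so each half is made from a different verbenone enantiomer by the same opening sequence.

Step 1
Reactants: 1 (1S,5S)-(−)-verbenone
Product: 2 (1S,4R,5R)-4-ethenyl-4,6,6-trimethylbicyclo[3.1.1]heptan-2-one
Conditions: vinylMgBr, CuBr·SMe2 (cat.), THF, −40 → 0 °C; aq NH4Cl
Reagents that add atoms: vinylmagnesium bromide C=C[Mg]Br
Why: Copper-catalysed conjugate addition of the vinyl Grignard reagent should deliver the vinyl group to C4 from the face opposite the gem-dimethyl bridge, which fixes the quaternary centre (later C10) with vinyl trans to the carbon that becomes the C5 isopropenyl group.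

Step 2
Reactants: 2 (1S,4R,5R)-4-ethenyl-4,6,6-trimethylbicyclo[3.1.1]heptan-2-one
Product: 4 (3R,4R)-3-ethenyl-3-methyl-4-(prop-1-en-2-yl)cyclohexan-1-one, via enol acetate 3 (not isolated)
Conditions: BF3·OEt2, Zn(OAc)2, Ac2O, rt; then K2CO3 (cat.), MeOH, rt
Reagents that add atoms: none
Why: Lewis-acid-mediated cyclobutane fragmentation of the nopinone (cleavage of the C1–C6 bond aligned with the carbonyl π-system, loss of a proton from the tertiary cation to give the isopropenyl group, trapping of the enolate as its acetate) followed by methanolysis should give the monocyclic ketone with C5 and C10 untouched.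

Step 3
Reactants: 4 (3R,4R)-3-ethenyl-3-methyl-4-(prop-1-en-2-yl)cyclohexan-1-one; 5 ethyl pyruvate
Product: 8 ethyl 2-[(4R,5R)-4-ethenyl-4-methyl-2-oxo-5-(prop-1-en-2-yl)cyclohexylidene]propanoate (E/Z mixture), via aldol adduct 6 (not isolated), via mesylate 7 (not isolated)
Conditions: LDA, THF, −78 °C; ethyl pyruvate, −78 °C; MsCl, −78 → 0 °C; DBU, rt
Reagents that add atoms: none
Why: Kinetic deprotonation should occur at the unhindered C7 methylene (C9 is neopentylic), and aldol addition to the keto group of the pyruvate followed by mesylation and E1cB elimination (aldol condensation) should give the tetrasubstituted C7=C11 alkene, whose geometry is irrelevant because both isomers converge in step 4.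

Step 4
Reactants: 8 ethyl 2-[(4R,5R)-4-ethenyl-4-methyl-2-oxo-5-(prop-1-en-2-yl)cyclohexylidene]propanoate
Product: 9 ethyl 2-[(4R,5R)-4-ethenyl-4-methyl-5-(prop-1-en-2-yl)-2-(trifluoromethanesulfonyloxy)cyclohex-1-en-1-yl]prop-2-enoate
Conditions: KHMDS, THF, −78 → 0 °C; then PhNTf2, 0 °C → rt; aq NH4Cl
Reagents that add atoms: N-phenylbis(trifluoromethanesulfonimide) O=S(=O)(N(c1ccccc1)S(=O)(=O)C(F)(F)F)C(F)(F)F
Why: Under equilibrating conditions the linear dienolate formed by γ-deprotonation at C13 should prevail over the cross-conjugated C9 enolate, and O-sulfonylation (enol triflate formation through a vinylogous enolate) gives the 2-triflyloxy diene.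

Step 5
Reactants: 9 ethyl 2-[(4R,5R)-4-ethenyl-4-methyl-5-(prop-1-en-2-yl)-2-(trifluoromethanesulfonyloxy)cyclohex-1-en-1-yl]prop-2-enoate
Product: 10 ethyl 2-[(4R,5R)-4-ethenyl-4-methyl-5-(prop-1-en-2-yl)cyclohex-1-en-1-yl]prop-2-enoate
Conditions: Pd(OAc)2 (cat.), PPh3, Bu3N, HCO2H, DMF, 60 °C
Reagents that add atoms: none
Why: Palladium-catalysed formate reduction of the enol triflate (oxidative addition, formate-to-hydride exchange, reductive elimination) should replace the C8 oxygen by hydrogen and leave the isolated alkenes and the acrylate untouched.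

Step 6
Reactants: 10 ethyl 2-[(4R,5R)-4-ethenyl-4-methyl-5-(prop-1-en-2-yl)cyclohex-1-en-1-yl]prop-2-enoate
Product: 11 2-[(4R,5R)-4-ethenyl-4-methyl-5-(prop-1-en-2-yl)cyclohex-1-en-1-yl]prop-2-enoic acid
Conditions: LiOH, THF–H2O, 0 °C → rt; then 1 M HCl to pH 3, 0 °C
Reagents that add atoms: lithium hydroxide [Li+].[OH-]
Why: Saponification of the unhindered ethyl ester should give the acid, which is kept cold and used at once because 2-substituted dienoic acids can undergo Diels–Alder dimerisation.

Step 7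
Reactants: 12 (1R,5R)-(+)-verbenone
Product: 13 (1R,4S,5S)-4-ethenyl-4,6,6-trimethylbicyclo[3.1.1]heptan-2-one
Conditions: vinylMgBr, CuBr·SMe2 (cat.), THF, −40 → 0 °C; aq NH4Cl
Reagents that add atoms: vinylmagnesium bromide C=C[Mg]Br
Why: Same copper-catalysed conjugate addition as in step 1 on the enantiomeric enone, setting C10′ with vinyl anti to the gem-dimethyl bridge.

Step 8
Reactants: 13 (1R,4S,5S)-4-ethenyl-4,6,6-trimethylbicyclo[3.1.1]heptan-2-one
Product: 15 (3S,4S)-3-ethenyl-3-methyl-4-(prop-1-en-2-yl)cyclohexan-1-one, via enol acetate 14 (not isolated)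
Conditions: BF3·OEt2, Zn(OAc)2, Ac2O, rt; then K2CO3 (cat.), MeOH, rt
Reagents that add atoms: none
Why: Same cyclobutane fragmentation and methanolysis as in step 2, giving the enantiomeric ketone.

Step 9
Reactants: 15 (3S,4S)-3-ethenyl-3-methyl-4-(prop-1-en-2-yl)cyclohexan-1-one; 16 methyl bromoacetate
Product: 18 methyl 2-[(1R,4S,5S)-4-ethenyl-4-methyl-2-oxo-5-(prop-1-en-2-yl)cyclohexyl]acetate, via C1 epimer 17 (not isolated)
Conditions: LDA, THF, −78 °C; methyl bromoacetate, DMPU, −78 → −20 °C; then NaOMe (cat.), MeOH, rt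
Reagents that add atoms: none
Why: Kinetic enolate formation at C7′ and SN2 alkylation with the bromoacetate, followed by base equilibration of the epimerisable α-centre, should place the side chain equatorial and cis to the C5′ isopropenyl group (7′R).

Step 10
Reactants: 18 methyl 2-[(1R,4S,5S)-4-ethenyl-4-methyl-2-oxo-5-(prop-1-en-2-yl)cyclohexyl]acetate
Product: 20 (3aR,5S,6S,7aR)-6-ethenyl-6-methyl-5-(prop-1-en-2-yl)hexahydro-1-benzofuran-2(3H)-one, via hydroxy ester 19 (not isolated)
Conditions: L-Selectride, THF, −78 °C → rt; aq NH4Cl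
Reagents that add atoms: none
Why: The bulky hydride should attack the C8′ ketone from the equatorial direction, away from the axial C10′ methyl group and the adjacent side chain, giving the axial alkoxide (8′R) cis to the ester arm, which lactonises on warming (diastereoselective reduction and lactonisation).

Step 11
Reactants: 20 (3aR,5S,6S,7aR)-6-ethenyl-6-methyl-5-(prop-1-en-2-yl)hexahydro-1-benzofuran-2(3H)-one
Product: 23 (3aR,5S,6S,7aR)-6-ethenyl-6-methyl-3-methylidene-5-(prop-1-en-2-yl)hexahydro-1-benzofuran-2(3H)-one, via Mannich base 21 (not isolated), via ammonium iodide 22 (not isolated)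
Conditions: LDA, THF, −78 °C; Eschenmoser's salt, −78 °C → rt; then MeI, MeOH, rt; then aq NaHCO3, CH2Cl2, rt
Reagents that add atoms: N,N-dimethylmethyleneiminium iodide (Eschenmoser's salt) C=[N+](C)C.[I-]
Why: Mannich reaction of the lactone enolate with the iminium salt, N-methylation and E1cB elimination of trimethylamine should give the α-methylene lactone.

Step 12
Reactants: 23 (3aR,5S,6S,7aR)-6-ethenyl-6-methyl-3-methylidene-5-(prop-1-en-2-yl)hexahydro-1-benzofuran-2(3H)-one
Product: 24 2-[(3S,3aR,5S,6S,7aR)-6-ethenyl-6-methyl-2-oxo-5-(prop-1-en-2-yl)octahydro-1-benzofuran-3-yl]acetic acid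
Conditions: HCO2K, 4CzIPN (cat.), thiol HAT catalyst (cat.), DMSO, blue LEDs, rt; then 1 M HCl
Reagents that add atoms: potassium formate [K+].[O-]C=O
Why: Radical hydrocarboxylation: the CO2 radical anion formed from formate by thiyl hydrogen abstraction adds to C13′ (Giese addition) and the C11′ radical takes hydrogen from the thiol on the convex face of the cis-fused bicycle, which should set 11′S with the new chain on the concave face.

Step 13
Reactants: 24 2-[(3S,3aR,5S,6S,7aR)-6-ethenyl-6-methyl-2-oxo-5-(prop-1-en-2-yl)octahydro-1-benzofuran-3-yl]acetic acid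
Product: 25 1,3-dioxoisoindolin-2-yl 2-[(3S,3aR,5S,6S,7aR)-6-ethenyl-6-methyl-2-oxo-5-(prop-1-en-2-yl)octahydro-1-benzofuran-3-yl]acetate
Conditions: N-hydroxyphthalimide, DIC, DMAP (cat.), CH2Cl2, 0 °C → rt
Reagents that add atoms: N-hydroxyphthalimide O=C1c2ccccc2C(=O)N1O
Why: Carbodiimide-mediated (Steglich-type) esterification with N-hydroxyphthalimide should give the redox-active ester without touching the lactone or the C11′ centre.

Step 14
Reactants: 11 2-[(4R,5R)-4-ethenyl-4-methyl-5-(prop-1-en-2-yl)cyclohex-1-en-1-yl]prop-2-enoic acid; 25 1,3-dioxoisoindolin-2-yl 2-[(3S,3aR,5S,6S,7aR)-6-ethenyl-6-methyl-2-oxo-5-(prop-1-en-2-yl)octahydro-1-benzofuran-3-yl]acetate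
Product: 26 target: (5R,8R,10R)-elema-1,3,7(11)-trien-12,8-olide joined at C13 to C13′ of (5′S,7′R,8′R,10′S,11′S)-elema-1′,3′-dien-12′,8′-olide
Conditions: 11 (1 equiv), 25 (1.3 equiv), fac-Ir(ppy)3 (1 mol %), Cu(MeCN)4PF6 (10 mol %), 4,4′-di-tert-butyl-2,2′-bipyridine (12 mol %), degassed DMA, blue LEDs, rt
Reagents that add atoms: none
Why: Proposed new method: photoexcited Ir(ppy)3 should reduce the N-acyloxyphthalimide 25, which loses phthalimide anion and CO2 to give the primary C13′ radical; this adds to C13, the acrylate terminus of 11, and the resulting allyl radical (C11/C8) is captured by the copper(II) carboxylate of the same molecule, C–O reductive elimination at C8 from allylcopper(III) (or oxidation to the allyl cation and collapse) closing the butenolide and returning copper(I), while the phthalimide anion takes up the acid proton. The closest known reaction types are the photoredox/copper decarboxylative carbo-oxygenation (alkyl-esterification) of 1,3-dienes and styrenes with redox-active esters and the radical–polar crossover carbolactonisation of alkenoic acids, here combined in an intramolecular 1,4-sense. The five-membered ring closes by O-attack of the C12 carboxylate on the C8 terminus of the C11–C7–C8 allyl unit, formally a 5-endo closure that leaves C7=C11 inside the new ring; it requires the carboxylate cis to C8, which σ–π isomerisation of the allylcopper intermediate can supply. C8 is the only new stereocentre: the ring oxygen has to lie in the plane of C7=C11 and is therefore delivered equatorially on the half-chair that keeps the C5 isopropenyl and C10 vinyl groups equatorial and the C10 methyl group axial, that is anti to that methyl group (8R), which is also the more stable epimer, so that any 8-epimer can be equilibrated through the acidic γ-proton. The step needs chemoselective attack of the nucleophilic alkyl radical at C13 in the presence of four isolated alkenes, which polarity matching with the only electron-poor, diene-conjugated alkene secures, and C–O rather than C–N or C–H termination, which the chelating carboxylate and the absence of a hydrogen donor favour.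

Compound list
1 | (1S,5S)-(−)-verbenone | O=C1C=C(C)[C@@H]2C[C@H]1C2(C)C | starting material
2 | (1S,4R,5R)-4-ethenyl-4,6,6-trimethylbicyclo[3.1.1]heptan-2-one | O=C1C[C@](C)(C=C)[C@@H]2C[C@H]1C2(C)C | intermediate
3 | (4R,5R)-5-ethenyl-5-methyl-4-(prop-1-en-2-yl)cyclohex-1-en-1-yl acetate (not isolated) | C=C[C@@]1(C)CC(OC(C)=O)=CC[C@@H]1C(=C)C | intermediate
4 | (3R,4R)-3-ethenyl-3-methyl-4-(prop-1-en-2-yl)cyclohexan-1-one | C=C[C@@]1(C)CC(=O)CC[C@@H]1C(=C)C | intermediate
5 | ethyl pyruvate | CC(=O)C(=O)OCC | starting material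
6 | ethyl 2-[(4R,5R)-4-ethenyl-4-methyl-2-oxo-5-(prop-1-en-2-yl)cyclohexyl]-2-hydroxypropanoate (diastereomers, not isolated) | C=C[C@@]1(C)CC(=O)C(C(C)(O)C(=O)OCC)C[C@@H]1C(=C)C | intermediate
7 | methanesulfonate of 6 (not isolated) | C=C[C@@]1(C)CC(=O)C(C(C)(OS(C)(=O)=O)C(=O)OCC)C[C@@H]1C(=C)C | intermediate
8 | ethyl 2-[(4R,5R)-4-ethenyl-4-methyl-2-oxo-5-(prop-1-en-2-yl)cyclohexylidene]propanoate (E/Z mixture) | C=C[C@@]1(C)CC(=O)C(=C(C)C(=O)OCC)C[C@@H]1C(=C)C | intermediate
9 | ethyl 2-[(4R,5R)-4-ethenyl-4-methyl-5-(prop-1-en-2-yl)-2-(trifluoromethanesulfonyloxy)cyclohex-1-en-1-yl]prop-2-enoate | C=C[C@@]1(C)CC(OS(=O)(=O)C(F)(F)F)=C(C(=C)C(=O)OCC)C[C@@H]1C(=C)C | intermediate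
10 | ethyl 2-[(4R,5R)-4-ethenyl-4-methyl-5-(prop-1-en-2-yl)cyclohex-1-en-1-yl]prop-2-enoate | C=C[C@@]1(C)CC=C(C(=C)C(=O)OCC)C[C@@H]1C(=C)C | intermediate
11 | 2-[(4R,5R)-4-ethenyl-4-methyl-5-(prop-1-en-2-yl)cyclohex-1-en-1-yl]prop-2-enoic acid | C=C[C@@]1(C)CC=C(C(=C)C(=O)O)C[C@@H]1C(=C)C | intermediate
12 | (1R,5R)-(+)-verbenone | O=C1C=C(C)[C@H]2C[C@@H]1C2(C)C | starting material
13 | (1R,4S,5S)-4-ethenyl-4,6,6-trimethylbicyclo[3.1.1]heptan-2-one | O=C1C[C@@](C)(C=C)[C@H]2C[C@@H]1C2(C)C | intermediate
14 | (4S,5S)-5-ethenyl-5-methyl-4-(prop-1-en-2-yl)cyclohex-1-en-1-yl acetate (not isolated) | C=C[C@]1(C)CC(OC(C)=O)=CC[C@H]1C(=C)C | intermediate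
15 | (3S,4S)-3-ethenyl-3-methyl-4-(prop-1-en-2-yl)cyclohexan-1-one | C=C[C@]1(C)CC(=O)CC[C@H]1C(=C)C | intermediate
16 | methyl bromoacetate | COC(=O)CBr | starting material
17 | methyl 2-[(1S,4S,5S)-4-ethenyl-4-methyl-2-oxo-5-(prop-1-en-2-yl)cyclohexyl]acetate (C1 epimer, not isolated) | C=C[C@]1(C)CC(=O)[C@H](CC(=O)OC)C[C@H]1C(=C)C | intermediate
18 | methyl 2-[(1R,4S,5S)-4-ethenyl-4-methyl-2-oxo-5-(prop-1-en-2-yl)cyclohexyl]acetate | C=C[C@]1(C)CC(=O)[C@@H](CC(=O)OC)C[C@H]1C(=C)C | intermediate
19 | methyl 2-[(1R,2R,4S,5S)-4-ethenyl-2-hydroxy-4-methyl-5-(prop-1-en-2-yl)cyclohexyl]acetate (not isolated) | C=C[C@]1(C)C[C@@H](O)[C@@H](CC(=O)OC)C[C@H]1C(=C)C | intermediate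
20 | (3aR,5S,6S,7aR)-6-ethenyl-6-methyl-5-(prop-1-en-2-yl)hexahydro-1-benzofuran-2(3H)-one | C=C[C@]1(C)C[C@H]2OC(=O)C[C@H]2C[C@H]1C(=C)C | intermediate
21 | 3-[(dimethylamino)methyl] derivative of 20 (not isolated) | C=C[C@]1(C)C[C@H]2OC(=O)C(CN(C)C)[C@H]2C[C@H]1C(=C)C | intermediate
22 | 3-[(trimethylammonio)methyl] derivative of 20, iodide (not isolated) | C=C[C@]1(C)C[C@H]2OC(=O)C(C[N+](C)(C)C)[C@H]2C[C@H]1C(=C)C.[I-] | intermediate
23 | (3aR,5S,6S,7aR)-6-ethenyl-6-methyl-3-methylidene-5-(prop-1-en-2-yl)hexahydro-1-benzofuran-2(3H)-one | C=C[C@]1(C)C[C@H]2OC(=O)C(=C)[C@H]2C[C@H]1C(=C)C | intermediate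
24 | 2-[(3S,3aR,5S,6S,7aR)-6-ethenyl-6-methyl-2-oxo-5-(prop-1-en-2-yl)octahydro-1-benzofuran-3-yl]acetic acid | OC(=O)C[C@@H]1C(=O)O[C@@H]2C[C@@](C)(C=C)[C@H](C(=C)C)C[C@H]12 | intermediate
25 | 1,3-dioxoisoindolin-2-yl ester of 24 | O=C(C[C@@H]1C(=O)O[C@@H]2C[C@@](C)(C=C)[C@H](C(=C)C)C[C@H]12)ON1C(=O)c2ccccc2C1=O | intermediate
26 | CNP0332736.1 | C=C[C@@]1(C)C[C@H]2OC(=O)C(CC[C@@H]3C(=O)O[C@@H]4C[C@@](C)(C=C)[C@H](C(=C)C)C[C@H]34)=C2C[C@@H]1C(=C)C | target

Total step count: 14. Longest linear sequence: 8 steps (steps 7–13, then step 14).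

Steps most likely to fail

Step 14 (proposed new method). The allyl radical may be reduced, dimerise or couple with phthalimide at copper instead of closing, and ring closure needs the carboxylate cis to C8 at the moment of C–O bond formation.

Step 4. Enolisation toward C9 instead of C13 would give the cross-conjugated triflate, and the dienolate may be sulfonylated on carbon. The fallback sets out from 4 (with 23 from the main route) and returns at 26, so that no dienoic acid is needed. The lithium enolate of 4 is added to dimethyl fumarate (Michael addition) to give dimethyl 2-[(4R,5R)-4-ethenyl-4-methyl-2-oxo-5-(prop-1-en-2-yl)cyclohexyl]butanedioate F1. LiOH gives the corresponding butanedioic acid F2, and DIC closes it to the cyclic anhydride F3. N-Hydroxyphthalimide with DMAP should open the anhydride at the less hindered carbonyl to the mono redox-active ester F4. Decarboxylative Giese addition of F4 to 23 (Ru(bpy)3(PF6)2, Hantzsch ester, iPr2NEt, blue LEDs) forms C13–C13′ and gives the γ-keto acid F5. Ac2O with NaOAc at 80 °C closes the pseudo-acid at C8 and eliminates to the enol lactone F6, which Et3N isomerises to the conjugated butenolide 26 with C8 set under thermodynamic control.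

Step 12. Electron transfer from the CO2 radical anion may reduce the methylene lactone instead of adding to it, thiyl radicals may isomerise the isopropenyl groups, and hydrogen transfer to C11′ may not be fully face-selective. The fallback sets out from 23 and returns at 24. A methoxycarbonyl radical generated from Se-phenyl O-methyl carbonoselenoate with (TMS)3SiH and AIBN (benzene, 80 °C) adds to C13′ and the C11′ radical is reduced from the convex face, giving methyl 2-[(3S,3aR,5S,6S,7aR)-6-ethenyl-6-methyl-2-oxo-5-(prop-1-en-2-yl)octahydro-1-benzofuran-3-yl]acetate F7. LiOH followed by acidification (the lactone re-closes) gives 24.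

Further compounds
F1 | step 4 | dimethyl 2-[(4R,5R)-4-ethenyl-4-methyl-2-oxo-5-(prop-1-en-2-yl)cyclohexyl]butanedioate (diastereomers) | C=C[C@@]1(C)CC(=O)C(C(CC(=O)OC)C(=O)OC)C[C@@H]1C(=C)C
F2 | step 4 | 2-[(4R,5R)-4-ethenyl-4-methyl-2-oxo-5-(prop-1-en-2-yl)cyclohexyl]butanedioic acid | C=C[C@@]1(C)CC(=O)C(C(CC(=O)O)C(=O)O)C[C@@H]1C(=C)C
F3 | step 4 | 3-[(4R,5R)-4-ethenyl-4-methyl-2-oxo-5-(prop-1-en-2-yl)cyclohexyl]oxolane-2,5-dione | C=C[C@@]1(C)CC(=O)C(C2CC(=O)OC2=O)C[C@@H]1C(=C)C
F4 | step 4 | 4-[(1,3-dioxoisoindolin-2-yl)oxy]-2-[(4R,5R)-4-ethenyl-4-methyl-2-oxo-5-(prop-1-en-2-yl)cyclohexyl]-4-oxobutanoic acid | C=C[C@@]1(C)CC(=O)C(C(CC(=O)ON2C(=O)c3ccccc3C2=O)C(=O)O)C[C@@H]1C(=C)C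
F5 | step 4 | 2-[(4R,5R)-4-ethenyl-4-methyl-2-oxo-5-(prop-1-en-2-yl)cyclohexyl]-4-[(3S,3aR,5S,6S,7aR)-6-ethenyl-6-methyl-2-oxo-5-(prop-1-en-2-yl)octahydro-1-benzofuran-3-yl]butanoic acid | C=C[C@@]1(C)CC(=O)C(C(CC[C@@H]2C(=O)O[C@@H]3C[C@@](C)(C=C)[C@H](C(=C)C)C[C@H]23)C(=O)O)C[C@@H]1C(=C)C
F6 | step 4 | enol lactone, the C7=C8 double-bond isomer of 26 (C11 epimers) | C=C[C@@]1(C)CC2=C(C(CC[C@@H]3C(=O)O[C@@H]4C[C@@](C)(C=C)[C@H](C(=C)C)C[C@H]34)C(=O)O2)C[C@@H]1C(=C)C
F7 | step 12 | methyl 2-[(3S,3aR,5S,6S,7aR)-6-ethenyl-6-methyl-2-oxo-5-(prop-1-en-2-yl)octahydro-1-benzofuran-3-yl]acetate | COC(=O)C[C@@H]1C(=O)O[C@@H]2C[C@@](C)(C=C)[C@H](C(=C)C)C[C@H]12
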